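## Analysis of the target

The target is a guaiane-type hydroazulene: a cyclopent-2-enone (C1–C5) fused through C1 and C5 to a cycloheptane (C1, C5–C10), with methyl groups on C4 and C10 and a 2-acetoxyprop-2-yl group (C11) on C7. It has five stereocentres, C1, C6, C7, C8 and C10 (1R,6R,7S,8R,10S). The C6 hydroxyl, the C7 side chain, the C8 acyloxy group and the C10 methyl lie on one face of the seven-membered ring, and the tertiary C1 hydroxyl lies on the other. Four oxygen functions must end up differentiated: a free allylic secondary alcohol (C6), an angelate (C8), a tertiary acetate (C11) and a free tertiary alcohol (C1) that is β to the ketone. The angelate isomerises easily to the tiglate, the C1 carbinol can suffer retro-aldol cleavage under base, and the tertiary acetate does not tolerate strong nucleophiles. The hard parts are the contiguous cis triad C6–C7–C8 on a flexible ring, the fully substituted C4=C5 enone oxidised at both γ-positions (C1 and C6), and the late differentiation of the oxygens. The strategy rests on the five atoms C3, C4, C5, C1 and C2: with C3 as a formyl carbon on an exocyclic C4=C5 alkene and C2 as an exocyclic methylene on C1, they form a pentadienyl array held on the neighbouring ring atoms C5 and C1, and joining C2 to C3 closes the five-membered ring.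

## Retrosynthetic reasoning

**Ester and protecting groups (40 ⇐ 39 ⇐ 36 + 37 ⇐ 35).** The C8–O acyl bond is cut last but one, because the angelate survives neither hydrogenation nor organometallic reagents and isomerises under base. The C8 and C6 oxygens therefore carry silyl groups of different lability: the C8 ether is removed first, 36 is acylated with 37, and the C6 ether is cleaved at the end. The tertiary acetate is already in place, and the tertiary C1 hydroxyl needs no protection.

**C1–O bond (35 ⇐ 33).** The C1 hydroxyl is γ to the ketone, so it can come from oxidation of the silyl dienol ether 33 at its terminal carbon. This postpones the retro-aldol-prone carbinol to the end. The oxidant must enter anti to the C10 methyl and the C6 silyloxy group, which flank the C1=C5 bond on the same face.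

**C2–C3 bond (33 ⇐ 30), the key disconnection.** Cutting C2–C3 opens the five-membered ring to the dienal 30, in which C3 is an aldehyde and C2 a methylene. No other cut of the cyclopentenone leaves all five ring carbons in one conjugated, ring-templated array at the correct oxidation level. Forward, O-silylation must trigger a 4π closure, and the cation must lose the C3 proton so that the product is directly the dienol ether needed for the C1 oxidation.

**C1=C2 methylene (30 ⇐ 26).** The methylene is attached last. Adding an isopropenyl group to an α-methylene ketone would give a doubly allylic tertiary alcohol that can transpose in two directions. With C1 still saturated in 26, the one-carbon unit is introduced at the γ-position by a vinylogous Mannich reaction and elimination.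

**C4–C5 bond and the enal (26 ⇐ 25 ⇐ 24 + 3).** The three carbons C3, C4 and C15 come from the isopropenyl reagent 3, added to the C5 ketone of 24. Oxidative 1,3-transposition of the tertiary allylic alcohol 25 then gives the tetrasubstituted enal without any olefination of a hindered ketone.

**Seven-membered ring and C10 (24 ⇐ 23 ⇐ 22 ⇐ 21 ⇐ 19 + 20).** The ring is cut at C1=C10 (ring-closing metathesis of a vinyl carbinol with a 1,1-disubstituted alkene) and at C5–C1 (addition of 20 to aldehyde 19). C10 is set afterwards by hydrogenation of enone 23 from the face opposite the three cis substituents. This leaves only one stereocentre to substrate control on the ring.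

**C11 (19 ⇐ 17 ⇐ 14).** The two methyl groups on C11 are cut back to a methyl ester. The tertiary alkoxide is acetylated as it forms, so no protecting group is spent on the tertiary alcohol. C5 is carried as a dimethyl acetal, which is inert to the methyl nucleophile.

**C6–C7 bond (14 ⇐ 12 ⇐ 9 + 10).** On the ring the C6 oxygen and the C7 side chain are cis, which is an anti relationship along the chain C5–C6–C7–C8. An aldol with C8 as the acyl carbon would therefore have to be anti-selective. With C11 as the acyl carbon the same relationship is syn between the C6 hydroxyl and the C8 branch, so a standard auxiliary-controlled syn aldol of imide 9 with aldehyde 10 sets C6 and C7.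

**C8 and the C9–C10 bond (9 ⇐ 6 ⇐ 4 ⇐ 2 + 3 ⇐ 1).** C8 is taken from the chiral pool: chlorohydrin ester 1 gives epoxide 2, which is opened at C9 by reagent 3. No stereoselective step is needed for this centre, and the acid 6 is joined to auxiliary 7.

## Alternatives that were turned down

**Alternative 1:** The seven-membered ring is cut at C6–C7 and C9–C10 into a cyclopentane fragment with two exocyclic alkenes and a vinylcarbenoid fragment. Forward, a chiral dirhodium tetracarboxylate would generate the carbenoid, cyclopropanate the exocyclic methylene (C6–C7) and the divinylcyclopropane would rearrange (C9–C10) to the hydroazulene A1, setting C10 under catalyst control. In its favour: the step is convergent, forms two bonds and the ring, and belongs to a well-established reaction class, so on precedent and on control of C10 it is stronger than the chosen key step. Against it for this target: A1 has C6 as a bare, doubly allylic methylene, C7 and C8 as sp2 carbons of a β-keto ester enol ether, and no C11 carbinol. C6, C7 and C8 would all have to be set afterwards on the ring, including an oxidation at C6 with facial control and an all-cis reduction/protonation sequence next to a β-keto ester. The chosen strategy instead fixes C6–C8 in the open chain from an auxiliary and the chiral pool, and leaves only C10 and C1 to the ring.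

**Alternative 2:** The ring is cut at C1–C10, with a 2,3-dimethylfuran standing in for the hydroxycyclopentenone. Forward, constant-current anodic oxidation of an aldehyde silyl enol ether would give a radical cation that the free furan α-carbon attacks, closing the seven-membered ring to the cyclohepta[b]furan A2. In its favour: anodic furan–enol ether couplings are known, the C6–C8 triad can be carried in the tether, and the furan is robust, so on precedent the step is stronger than the chosen one. Against it: A2 carries a formyl group on C10 that must be reduced to a methyl group over several steps, and its configuration arises in a radical-cation closure with uncertain control. The carbocyclic five-membered ring is still missing; it would need oxidative furan opening and an aldol reclosure that must also set C1. The chosen key step makes the carbocycle itself at the correct oxidation level and leaves one oxidation.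

**Alternative 3:** Three bonds are cut at once (C1–C5, C2–C3, C3–C4), leading back to an open-chain allene–yne and CO. Forward, [Rh(CO)2Cl]2 under CO would couple the alkyne, the distal allene double bond and CO to the bicyclic dienone A3, with alkenes at C4–C5 and C1–C10. In its favour: it is the most step-economic construction of the skeleton and rhodium allenic Pauson–Khand reactions to five–seven systems are established, so it is stronger on both points. Against it: in A3 both C1 and C10 are sp2. The target would need a net hydration of the tetrasubstituted C1=C10 bond of a cross-conjugated dienone that sets two stereocentres (C1–OH and C10–H, cis to each other) in one operation, for which no reliable facial control can be named. The chosen strategy sets C10 by hydrogenation of a simple enone before the bicycle exists, and introduces the C1 oxygen onto a diene whose two neighbouring substituents shield the same face.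

Key step: step 19

Remark: ring atoms are referred to by the guaiane locants C1–C15 of the analysis; TBS = tert-butyldimethylsilyl, TES = triethylsilyl.
Remark: 2,2-dimethoxyacetaldehyde (10) is used as the anhydrous monomer, obtained by extraction and distillation of the commercial aqueous solution.
Remark: 21, 22 and 25 are carried as C5 epimers, 26–28 as alkene isomers (28 also as C1 epimers); these elements are removed in steps 13, 16 and 18 or equilibrated in step 19.

## Steps

Step 1
Reactants: 1 ethyl (3S)-4-chloro-3-hydroxybutanoate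
Product: 2 ethyl 2-[(2S)-oxiran-2-yl]acetate
Conditions: Ag2O, 1,2-dimethoxyethane, 60 °C
Reagents that add atoms: none
Why: Silver-assisted intramolecular Williamson etherification; the hydroxyl displaces the primary chloride while Ag2O takes up HCl without enolising the ester. The C–O bond of the carbinol carbon (later C8) is not touched, so its configuration is retained.

Step 2
Reactants: 2 ethyl 2-[(2S)-oxiran-2-yl]acetate; 3 prop-1-en-2-ylmagnesium bromide
Product: 4 ethyl (3R)-3-hydroxy-5-methylhex-5-enoate
Conditions: CuI (cat.), THF, −40 °C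
Reagents that add atoms: none
Why: Copper-catalysed Grignard opening of a terminal epoxide at the unsubstituted carbon (SN2) should be faster at −40 °C than addition to the ethyl ester. It forms the C9–C10 bond and leaves the carbinol centre untouched.

Step 3
Reactants: 4 ethyl (3R)-3-hydroxy-5-methylhex-5-enoate
Product: 5 ethyl (3R)-5-methyl-3-(triethylsilyloxy)hex-5-enoate
Conditions: TESCl, imidazole, CH2Cl2, 0 °C → rt
Reagents that add atoms: chlorotriethylsilane, CC[Si](Cl)(CC)CC
Why: Standard silylation of a secondary alcohol. The triethylsilyl ether is chosen because it must later be cleaved in the presence of a tert-butyldimethylsilyl ether.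

Step 4
Reactants: 5 ethyl (3R)-5-methyl-3-(triethylsilyloxy)hex-5-enoate
Product: 6 (3R)-5-methyl-3-(triethylsilyloxy)hex-5-enoic acid
Conditions: LiOH, THF/H2O, 0 °C → rt; then dilute HCl to pH 4, 0 °C
Reagents that add atoms: lithium hydroxide, [Li+].[OH-]
Why: Saponification of an ethyl ester; low temperature and a pH-controlled work-up avoid β-elimination and loss of the silyl ether.

Step 5
Reactants: 6 (3R)-5-methyl-3-(triethylsilyloxy)hex-5-enoic acid; 7 (4R)-4-benzyl-1,3-oxazolidin-2-one
Product: 9 (4R)-4-benzyl-3-[(3R)-5-methyl-3-(triethylsilyloxy)hex-5-enoyl]-1,3-oxazolidin-2-one, via mixed pivalic anhydride 8 (not isolated)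
Conditions: PivCl, Et3N, THF, −20 °C; then 7, LiCl, rt
Reagents that add atoms: none
Why: N-Acylation of the oxazolidinone through the mixed pivalic anhydride with LiCl activation, which avoids strongly basic conditions that could eliminate the β-silyloxy group. The (R)-auxiliary is the enantiomer that gives the required sense at C7 and C6 in step 6.

Step 6
Reactants: 9 (4R)-4-benzyl-3-[(3R)-5-methyl-3-(triethylsilyloxy)hex-5-enoyl]-1,3-oxazolidin-2-one; 10 2,2-dimethoxyacetaldehyde
Product: 12 (4R)-4-benzyl-3-[(2S,3R)-2-[(1R)-1-hydroxy-2,2-dimethoxyethyl]-5-methyl-3-(triethylsilyloxy)hex-5-enoyl]-1,3-oxazolidin-2-one, via boron enolate 11 (not isolated)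
Conditions: Bu2BOTf, iPr2NEt, CH2Cl2, 0 °C; 10, −78 → 0 °C; then pH 7 buffer, MeOH, H2O2, 0 °C
Reagents that add atoms: none
Why: Evans syn aldol reaction: the (Z)-dibutylboron enolate reacts through a closed Zimmerman–Traxler transition state in which the benzyl group of the auxiliary shields one enolate face. This forms C6–C7 and sets C7 and C6 with the C6 hydroxyl syn to the C8 branch (cis on the later ring); auxiliary control should override the small bias of the existing C8 centre.

Step 7
Reactants: 12 (4R)-4-benzyl-3-[(2S,3R)-2-[(1R)-1-hydroxy-2,2-dimethoxyethyl]-5-methyl-3-(triethylsilyloxy)hex-5-enoyl]-1,3-oxazolidin-2-one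
Product: 13 methyl (2S,3R)-2-[(1R)-1-hydroxy-2,2-dimethoxyethyl]-5-methyl-3-(triethylsilyloxy)hex-5-enoate
Conditions: MeMgBr, MeOH, CH2Cl2, 0 °C
Reagents that add atoms: methanol, CO
Why: Transesterification of an aldol imide with methoxymagnesium bromide; the magnesium alkoxide of the free C6 hydroxyl chelates the exocyclic carbonyl, so methoxide attacks there and the auxiliary is released without retro-aldol cleavage or epimerisation.

Step 8
Reactants: 13 methyl (2S,3R)-2-[(1R)-1-hydroxy-2,2-dimethoxyethyl]-5-methyl-3-(triethylsilyloxy)hex-5-enoate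
Product: 14 methyl (2R,3R)-2-[(1R)-1-(tert-butyldimethylsilyloxy)-2,2-dimethoxyethyl]-5-methyl-3-(triethylsilyloxy)hex-5-enoate
Conditions: TBSOTf, 2,6-lutidine, CH2Cl2, −78 °C
Reagents that add atoms: tert-butyldimethylsilyl triflate, CC(C)(C)[Si](C)(C)OS(=O)(=O)C(F)(F)F
Why: Silylation of a hindered secondary alcohol with the silyl triflate; at −78 °C the hydroxyl should react much faster than the dimethyl acetal is ionised. (The C2 descriptor changes only because the priorities change.)

Step 9
Reactants: 14 methyl (2R,3R)-2-[(1R)-1-(tert-butyldimethylsilyloxy)-2,2-dimethoxyethyl]-5-methyl-3-(triethylsilyloxy)hex-5-enoate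
Product: 17 2-[(2R,3R,4R)-2-(tert-butyldimethylsilyloxy)-1,1-dimethoxy-6-methyl-4-(triethylsilyloxy)hept-6-en-3-yl]propan-2-yl acetate, via methyl ketone 15 (not isolated), via magnesium alkoxide 16 (not isolated)
Conditions: MeMgBr, LaCl3·2LiCl, THF, 0 °C → rt; then Ac2O, DMAP (cat.), 0 °C → rt
Reagents that add atoms: methylmagnesium bromide, C[Mg]Br; acetic anhydride, CC(=O)OC(C)=O
Why: Double Grignard addition to the ester builds the tertiary carbinol C11; the lanthanum salt suppresses enolisation of the intermediate ketone and with it β-elimination of the silyloxy groups. Trapping the tertiary alkoxide in the flask with the anhydride gives the hindered acetate without a separate forcing acylation.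

Step 10
Reactants: 17 2-[(2R,3R,4R)-2-(tert-butyldimethylsilyloxy)-1,1-dimethoxy-6-methyl-4-(triethylsilyloxy)hept-6-en-3-yl]propan-2-yl acetate
Product: 19 2-[(2R,3R,4R)-2-(tert-butyldimethylsilyloxy)-6-methyl-1-oxo-4-(triethylsilyloxy)hept-6-en-3-yl]propan-2-yl acetate, via collidinium adduct 18 (not isolated)
Conditions: TESOTf, 2,4,6-collidine, CH2Cl2, 0 °C; then H2O
Reagents that add atoms: water, O
Why: Acetal cleavage by the silyl triflate–pyridine base method: the triflate ionises the acetal, the base holds the oxocarbenium ion as a pyridinium adduct, and water releases the aldehyde. The conditions are non-acidic and should spare both silyl ethers and the tertiary acetate.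

Step 11
Reactants: 19 2-[(2R,3R,4R)-2-(tert-butyldimethylsilyloxy)-6-methyl-1-oxo-4-(triethylsilyloxy)hept-6-en-3-yl]propan-2-yl acetate; 20 ethenylmagnesium bromide
Product: 21 2-[(4R,5R,6R)-4-(tert-butyldimethylsilyloxy)-3-hydroxy-8-methyl-6-(triethylsilyloxy)nona-1,8-dien-5-yl]propan-2-yl acetate (C3 epimers)
Conditions: THF, −78 °C
Reagents that add atoms: none
Why: Grignard addition to an aldehyde at −78 °C is much faster than attack on the hindered tertiary acetate. The new carbinol centre (C5) is oxidised in step 13, so its configuration is immaterial.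

Step 12
Reactants: 21 2-[(4R,5R,6R)-4-(tert-butyldimethylsilyloxy)-3-hydroxy-8-methyl-6-(triethylsilyloxy)nona-1,8-dien-5-yl]propan-2-yl acetate (C3 epimers)
Product: 22 2-[(1R,2R,7R)-2-(tert-butyldimethylsilyloxy)-3-hydroxy-5-methyl-7-(triethylsilyloxy)cyclohept-4-en-1-yl]propan-2-yl acetate (C3 epimers)
Conditions: second-generation Grubbs catalyst (cat.), CH2Cl2 (high dilution), 40 °C
Reagents that add atoms: none
Why: Ring-closing metathesis between the vinyl carbinol and the 1,1-disubstituted alkene closes the seven-membered ring at C1=C10 with loss of ethene. The three contiguous substituents favour the folded conformer.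

Step 13
Reactants: 22 2-[(1R,2R,7R)-2-(tert-butyldimethylsilyloxy)-3-hydroxy-5-methyl-7-(triethylsilyloxy)cyclohept-4-en-1-yl]propan-2-yl acetate (C3 epimers)
Product: 23 2-[(1R,2R,7R)-2-(tert-butyldimethylsilyloxy)-5-methyl-3-oxo-7-(triethylsilyloxy)cyclohept-4-en-1-yl]propan-2-yl acetate
Conditions: Dess–Martin periodinane, NaHCO3, CH2Cl2, 0 °C → rt
Reagents that add atoms: none
Why: Dess–Martin oxidation of the allylic alcohol removes the C5 stereocentre and gives the conjugated enone, whose C=C bond is hydrogenated cleanly.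

Step 14
Reactants: 23 2-[(1R,2R,7R)-2-(tert-butyldimethylsilyloxy)-5-methyl-3-oxo-7-(triethylsilyloxy)cyclohept-4-en-1-yl]propan-2-yl acetate
Product: 24 2-[(1R,2R,5S,7R)-2-(tert-butyldimethylsilyloxy)-5-methyl-3-oxo-7-(triethylsilyloxy)cycloheptyl]propan-2-yl acetate
Conditions: H2 (1 atm), palladium on carbon, EtOAc, rt
Reagents that add atoms: none
Why: Heterogeneous hydrogenation of the enone C=C; hydrogen should add to the face opposite the three cis substituents at C6, C7 and C8, which places the C10 methyl on their face (substrate control). Ethyl acetate as solvent avoids palladium-induced loss of the triethylsilyl ether.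

Step 15
Reactants: 24 2-[(1R,2R,5S,7R)-2-(tert-butyldimethylsilyloxy)-5-methyl-3-oxo-7-(triethylsilyloxy)cycloheptyl]propan-2-yl acetate; 3 prop-1-en-2-ylmagnesium bromide
Product: 25 2-[(1R,2R,5S,7R)-2-(tert-butyldimethylsilyloxy)-3-hydroxy-5-methyl-3-(prop-1-en-2-yl)-7-(triethylsilyloxy)cycloheptyl]propan-2-yl acetate (C3 epimers)
Conditions: LaCl3·2LiCl, THF, −78 °C
Reagents that add atoms: none
Why: Lanthanide-promoted 1,2-addition of an alkenyl Grignard reagent to a hindered, enolisable ketone; at −78 °C the ketone should react faster than the tertiary acetate. The configuration of the new carbinol centre is lost in step 16.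

Step 16
Reactants: 25 2-[(1R,2R,5S,7R)-2-(tert-butyldimethylsilyloxy)-3-hydroxy-5-methyl-3-(prop-1-en-2-yl)-7-(triethylsilyloxy)cycloheptyl]propan-2-yl acetate (C3 epimers)
Product: 26 2-[(1R,2R,5R,7R)-2-(tert-butyldimethylsilyloxy)-5-methyl-3-(1-oxopropan-2-ylidene)-7-(triethylsilyloxy)cycloheptyl]propan-2-yl acetate (alkene isomers)
Conditions: pyridinium chlorochromate [C5H5NH][CrO3Cl], NaOAc, 4 Å molecular sieves, CH2Cl2, rt
Reagents that add atoms: pyridinium chlorochromate, c1cc[nH+]cc1.[O-][Cr](=O)(=O)Cl
Why: Dauben–Babler oxidative transposition: the tertiary allylic chromate ester undergoes [3,3] shift to the primary allylic chromate, which is oxidised to the α-methyl enal. With C1 still a saturated methylene only the isopropenyl group can take part, so the regiochemistry is unambiguous.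

Step 17
Reactants: 26 2-[(1R,2R,5R,7R)-2-(tert-butyldimethylsilyloxy)-5-methyl-3-(1-oxopropan-2-ylidene)-7-(triethylsilyloxy)cycloheptyl]propan-2-yl acetate (alkene isomers)
Product: 28 2-[(1R,2R,5S,7R)-2-(tert-butyldimethylsilyloxy)-4-[(dimethylamino)methyl]-5-methyl-3-(1-oxopropan-2-ylidene)-7-(triethylsilyloxy)cycloheptyl]propan-2-yl acetate (C4 epimers; alkene isomers), via silyl dienol ether 27 (not isolated)
Conditions: TMSOTf, Et3N, CH2Cl2, 0 °C; then dimethylmethylideneammonium iodide, 0 °C → rt; aq. NaHCO3
Reagents that add atoms: dimethylmethylideneammonium iodide (Eschenmoser's salt), C=[N+](C)C.[I-]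
Why: Vinylogous Mannich reaction: soft enolisation should remove a γ-hydrogen from the unhindered C1 methylene and not from the silyloxy-bearing C6 methine. The 1-silyloxydiene then attacks the iminium ion at the γ-carbon, since α-attack would create a quaternary centre; this is the dienol ether route used for γ-methylenation of enones.

Step 18
Reactants: 28 2-[(1R,2R,5S,7R)-2-(tert-butyldimethylsilyloxy)-4-[(dimethylamino)methyl]-5-methyl-3-(1-oxopropan-2-ylidene)-7-(triethylsilyloxy)cycloheptyl]propan-2-yl acetate (C4 epimers; alkene isomers)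
Product: 30 2-[(1R,2R,3E,5S,7R)-2-(tert-butyldimethylsilyloxy)-5-methyl-4-methylidene-3-(1-oxopropan-2-ylidene)-7-(triethylsilyloxy)cycloheptyl]propan-2-yl acetate, via ammonium iodide 29 (not isolated)
Conditions: MeI, CH2Cl2, rt; then DBU, 0 °C; used at once
Reagents that add atoms: none
Why: Quaternisation and vinylogous E1cB (Hofmann-type) elimination: the C1 hydrogen is acidified by the enal and trimethylamine leaves from C2, giving the exocyclic methylene. Rotation about C4–C5 in the dienolate should let the smaller formyl group take the inside position next to C1, the geometry needed in step 19.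

Step 19
Reactants: 30 2-[(1R,2R,3E,5S,7R)-2-(tert-butyldimethylsilyloxy)-5-methyl-4-methylidene-3-(1-oxopropan-2-ylidene)-7-(triethylsilyloxy)cycloheptyl]propan-2-yl acetate
Product: 33 2-[(4R,5R,6R,8S)-2,4-bis(tert-butyldimethylsilyloxy)-3,8-dimethyl-6-(triethylsilyloxy)-1,4,5,6,7,8-hexahydroazulen-5-yl]propan-2-yl acetate, via silyloxypentadienyl cation 31 (not isolated), via cyclopentenyl cation 32 (not isolated)
Conditions: TBSOTf, 2,6-lutidine, CH2Cl2, −78 → −20 °C
Reagents that add atoms: tert-butyldimethylsilyl triflate, CC(C)(C)[Si](C)(C)OS(=O)(=O)C(F)(F)F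
Why: Proposed new method: the silyl triflate silylates the aldehyde oxygen of 30 to give the 1-silyloxypentadienyl cation 31, which spans C3, C4, C5, C1 and C2 and is held U-shaped because C5 and C1 are neighbours in the seven-membered ring. Thermally allowed conrotatory 4π electrocyclisation joins C2 to C3 and closes the five-membered ring, giving the allyl cation 32 over C4, C5 and C1. Lutidine then removes the C3 proton, the only proton whose loss gives a donor-substituted, fully conjugated diene, so the silyl dienol ether 33 is formed and not a cyclopentenone. The closest known reaction is the Brønsted or Lewis acid-promoted iso-Nazarov cyclisation of 2,4-dienals to cyclopent-2-enones; new here are the silyl triflate as stoichiometric activator and the interception of the product as its silyl dienol ether. No stereocentre is formed, since C3 ends sp2. The step needs O-silylation of the aldehyde in preference to the ester and ether oxygens, ring closure faster than loss of the C6 proton from 31 (which would give an open silyl trienol ether), and the formyl group cis to C1; the last is set in step 18 and, for any minor isomer, should be reached by rotation about the C4–C5 bond, whose double-bond character is reduced in the cation. Low temperature and the hindered base should suppress oxa-6π closure to a 2H-pyran and Diels–Alder dimerisation of the s-cis diene.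

Step 20
Reactants: 33 2-[(4R,5R,6R,8S)-2,4-bis(tert-butyldimethylsilyloxy)-3,8-dimethyl-6-(triethylsilyloxy)-1,4,5,6,7,8-hexahydroazulen-5-yl]propan-2-yl acetate
Product: 35 2-[(4R,5R,6R,8S,8aR)-4-(tert-butyldimethylsilyloxy)-8a-hydroxy-3,8-dimethyl-2-oxo-6-(triethylsilyloxy)-1,2,4,5,6,7,8,8a-octahydroazulen-5-yl]propan-2-yl acetate, via vinyl epoxide 34 (not isolated)
Conditions: dimethyldioxirane (acetone solution), CH2Cl2, −78 °C; then THF/pH 5 aqueous buffer, 0 °C
Reagents that add atoms: dimethyldioxirane, CC1(C)OO1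
Why: Vinylogous Rubottom oxidation: the dioxirane epoxidises the electron-rich C1=C5 bond of the silyl dienol ether, the epoxide opens with the push of the enol ether, and hydrolysis of the silyl oxocarbenium ion gives the γ-hydroxy enone. The oxidant should approach anti to the C10 methyl and the C6 silyloxy group, which flank the alkene on the same face, and so set C1.

Step 21
Reactants: 35 2-[(4R,5R,6R,8S,8aR)-4-(tert-butyldimethylsilyloxy)-8a-hydroxy-3,8-dimethyl-2-oxo-6-(triethylsilyloxy)-1,2,4,5,6,7,8,8a-octahydroazulen-5-yl]propan-2-yl acetate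
Product: 36 2-[(4R,5R,6R,8S,8aR)-4-(tert-butyldimethylsilyloxy)-6,8a-dihydroxy-3,8-dimethyl-2-oxo-1,2,4,5,6,7,8,8a-octahydroazulen-5-yl]propan-2-yl acetate
Conditions: HF·pyridine, pyridine, THF, 0 °C
Reagents that add atoms: none
Why: Buffered hydrogen fluoride–pyridine cleaves the secondary triethylsilyl ether much faster than the hindered secondary tert-butyldimethylsilyl ether. The tertiary C1 hydroxyl is inert.

Step 22
Reactants: 36 2-[(4R,5R,6R,8S,8aR)-4-(tert-butyldimethylsilyloxy)-6,8a-dihydroxy-3,8-dimethyl-2-oxo-1,2,4,5,6,7,8,8a-octahydroazulen-5-yl]propan-2-yl acetate; 37 (2Z)-2-methylbut-2-enoic acid (angelic acid)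
Product: 39 (4R,5R,6R,8S,8aR)-5-(2-acetoxypropan-2-yl)-4-(tert-butyldimethylsilyloxy)-8a-hydroxy-3,8-dimethyl-2-oxo-1,2,4,5,6,7,8,8a-octahydroazulen-6-yl (2Z)-2-methylbut-2-enoate, via mixed anhydride 38 (not isolated)
Conditions: 37, 2,4,6-trichlorobenzoyl chloride, Et3N, toluene, rt; then 36, 75 °C
Reagents that add atoms: none
Why: Yamaguchi esterification through the mixed 2,4,6-trichlorobenzoic anhydride, run without 4-(dimethylamino)pyridine so that the (Z)-alkene is not isomerised to the tiglate. Only the secondary C8 hydroxyl should be acylated; the tertiary C1 hydroxyl is too hindered.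

Step 23
Reactants: 39 (4R,5R,6R,8S,8aR)-5-(2-acetoxypropan-2-yl)-4-(tert-butyldimethylsilyloxy)-8a-hydroxy-3,8-dimethyl-2-oxo-1,2,4,5,6,7,8,8a-octahydroazulen-6-yl (2Z)-2-methylbut-2-enoate
Product: 40 (4R,5S,6R,8S,8aR)-5-(2-acetoxypropan-2-yl)-4,8a-dihydroxy-3,8-dimethyl-2-oxo-1,2,4,5,6,7,8,8a-octahydroazulen-6-yl (2Z)-2-methylbut-2-enoate
Conditions: HF·pyridine, THF, 0 °C → rt
Reagents that add atoms: none
Why: Fluoride-induced cleavage of the last silyl ether under mildly acidic conditions that should leave the angelate, the tertiary acetate and the β-hydroxy ketone untouched. (The C5 descriptor changes only because the priorities change.)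

## Compound list

1 | ethyl (3S)-4-chloro-3-hydroxybutanoate | ClC[C@@H](O)CC(=O)OCC | starting material
2 | ethyl 2-[(2S)-oxiran-2-yl]acetate | C1O[C@H]1CC(=O)OCC | intermediate
3 | prop-1-en-2-ylmagnesium bromide (isopropenylmagnesium bromide) | CC(=C)[Mg]Br | starting material
4 | ethyl (3R)-3-hydroxy-5-methylhex-5-enoate | CC(=C)C[C@@H](O)CC(=O)OCC | intermediate
5 | ethyl (3R)-5-methyl-3-(triethylsilyloxy)hex-5-enoate | CC(=C)C[C@@H](O[Si](CC)(CC)CC)CC(=O)OCC | intermediate
6 | (3R)-5-methyl-3-(triethylsilyloxy)hex-5-enoic acid | CC(=C)C[C@@H](O[Si](CC)(CC)CC)CC(=O)O | intermediate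
7 | (4R)-4-benzyl-1,3-oxazolidin-2-one | O=C1N[C@H](Cc2ccccc2)CO1 | starting material
8 | mixed anhydride of 6 and pivalic acid (formed in the flask) | CC(=C)C[C@@H](O[Si](CC)(CC)CC)CC(=O)OC(=O)C(C)(C)C | intermediate
9 | (4R)-4-benzyl-3-[(3R)-5-methyl-3-(triethylsilyloxy)hex-5-enoyl]-1,3-oxazolidin-2-one | CC(=C)C[C@@H](O[Si](CC)(CC)CC)CC(=O)N1[C@H](Cc2ccccc2)COC1=O | intermediate
10 | 2,2-dimethoxyacetaldehyde | COC(OC)C=O | starting material
11 | dibutylboron (Z)-enolate of 9 (formed in the flask) | CC(=C)C[C@@H](O[Si](CC)(CC)CC)/C=C(\OB(CCCC)CCCC)N1[C@H](Cc2ccccc2)COC1=O | intermediate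
12 | (4R)-4-benzyl-3-[(2S,3R)-2-[(1R)-1-hydroxy-2,2-dimethoxyethyl]-5-methyl-3-(triethylsilyloxy)hex-5-enoyl]-1,3-oxazolidin-2-one | CC(=C)C[C@@H](O[Si](CC)(CC)CC)[C@H]([C@@H](O)C(OC)OC)C(=O)N1[C@H](Cc2ccccc2)COC1=O | intermediate
13 | methyl (2S,3R)-2-[(1R)-1-hydroxy-2,2-dimethoxyethyl]-5-methyl-3-(triethylsilyloxy)hex-5-enoate | CC(=C)C[C@@H](O[Si](CC)(CC)CC)[C@H]([C@@H](O)C(OC)OC)C(=O)OC | intermediate
14 | methyl (2R,3R)-2-[(1R)-1-(tert-butyldimethylsilyloxy)-2,2-dimethoxyethyl]-5-methyl-3-(triethylsilyloxy)hex-5-enoate | CC(=C)C[C@@H](O[Si](CC)(CC)CC)[C@H]([C@@H](O[Si](C)(C)C(C)(C)C)C(OC)OC)C(=O)OC | intermediate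
15 | (3R,4R)-3-[(1R)-1-(tert-butyldimethylsilyloxy)-2,2-dimethoxyethyl]-6-methyl-4-(triethylsilyloxy)hept-6-en-2-one (formed in the flask) | CC(=C)C[C@@H](O[Si](CC)(CC)CC)[C@H]([C@@H](O[Si](C)(C)C(C)(C)C)C(OC)OC)C(C)=O | intermediate
16 | bromomagnesium 2-[(2R,3R,4R)-2-(tert-butyldimethylsilyloxy)-1,1-dimethoxy-6-methyl-4-(triethylsilyloxy)hept-6-en-3-yl]propan-2-olate (formed in the flask) | CC(=C)C[C@@H](O[Si](CC)(CC)CC)[C@H]([C@@H](O[Si](C)(C)C(C)(C)C)C(OC)OC)C(C)(C)O[Mg]Br | intermediate
17 | 2-[(2R,3R,4R)-2-(tert-butyldimethylsilyloxy)-1,1-dimethoxy-6-methyl-4-(triethylsilyloxy)hept-6-en-3-yl]propan-2-yl acetate | CC(=C)C[C@@H](O[Si](CC)(CC)CC)[C@H]([C@@H](O[Si](C)(C)C(C)(C)C)C(OC)OC)C(C)(C)OC(C)=O | intermediate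
18 | N-(1-methoxyalkyl)-2,4,6-trimethylpyridinium triflate derived from 17 at C5 (formed in the flask; C5 epimers) | CC(=C)C[C@@H](O[Si](CC)(CC)CC)[C@H]([C@@H](O[Si](C)(C)C(C)(C)C)C(OC)[n+]1c(C)cc(C)cc1C)C(C)(C)OC(C)=O.[O-]S(=O)(=O)C(F)(F)F | intermediate
19 | 2-[(2R,3R,4R)-2-(tert-butyldimethylsilyloxy)-6-methyl-1-oxo-4-(triethylsilyloxy)hept-6-en-3-yl]propan-2-yl acetate | CC(=C)C[C@@H](O[Si](CC)(CC)CC)[C@H]([C@@H](O[Si](C)(C)C(C)(C)C)C=O)C(C)(C)OC(C)=O | intermediate
20 | ethenylmagnesium bromide (vinylmagnesium bromide) | C=C[Mg]Br | starting material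
21 | 2-[(4R,5R,6R)-4-(tert-butyldimethylsilyloxy)-3-hydroxy-8-methyl-6-(triethylsilyloxy)nona-1,8-dien-5-yl]propan-2-yl acetate (C3 epimers) | CC(=C)C[C@@H](O[Si](CC)(CC)CC)[C@H]([C@@H](O[Si](C)(C)C(C)(C)C)C(O)C=C)C(C)(C)OC(C)=O | intermediate
22 | 2-[(1R,2R,7R)-2-(tert-butyldimethylsilyloxy)-3-hydroxy-5-methyl-7-(triethylsilyloxy)cyclohept-4-en-1-yl]propan-2-yl acetate (C3 epimers) | CC[Si](CC)(CC)O[C@@H]1CC(C)=CC(O)[C@H](O[Si](C)(C)C(C)(C)C)[C@@H]1C(C)(C)OC(C)=O | intermediate
23 | 2-[(1R,2R,7R)-2-(tert-butyldimethylsilyloxy)-5-methyl-3-oxo-7-(triethylsilyloxy)cyclohept-4-en-1-yl]propan-2-yl acetate | CC[Si](CC)(CC)O[C@@H]1CC(C)=CC(=O)[C@H](O[Si](C)(C)C(C)(C)C)[C@@H]1C(C)(C)OC(C)=O | intermediate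
24 | 2-[(1R,2R,5S,7R)-2-(tert-butyldimethylsilyloxy)-5-methyl-3-oxo-7-(triethylsilyloxy)cycloheptyl]propan-2-yl acetate | CC[Si](CC)(CC)O[C@@H]1C[C@H](C)CC(=O)[C@H](O[Si](C)(C)C(C)(C)C)[C@@H]1C(C)(C)OC(C)=O | intermediate
25 | 2-[(1R,2R,5S,7R)-2-(tert-butyldimethylsilyloxy)-3-hydroxy-5-methyl-3-(prop-1-en-2-yl)-7-(triethylsilyloxy)cycloheptyl]propan-2-yl acetate (C3 epimers) | CC[Si](CC)(CC)O[C@@H]1C[C@H](C)CC(O)(C(C)=C)[C@H](O[Si](C)(C)C(C)(C)C)[C@@H]1C(C)(C)OC(C)=O | intermediate
26 | 2-[(1R,2R,5R,7R)-2-(tert-butyldimethylsilyloxy)-5-methyl-3-(1-oxopropan-2-ylidene)-7-(triethylsilyloxy)cycloheptyl]propan-2-yl acetate (alkene isomers) | CC[Si](CC)(CC)O[C@@H]1C[C@H](C)CC(=C(C)C=O)[C@H](O[Si](C)(C)C(C)(C)C)[C@@H]1C(C)(C)OC(C)=O | intermediate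
27 | trimethylsilyl dienol ether of 26 with C1=C5 and C3=C4 double bonds (formed in the flask) | CC[Si](CC)(CC)O[C@@H]1C[C@H](C)C=C(C(C)=CO[Si](C)(C)C)[C@H](O[Si](C)(C)C(C)(C)C)[C@@H]1C(C)(C)OC(C)=O | intermediate
28 | 2-[(1R,2R,5S,7R)-2-(tert-butyldimethylsilyloxy)-4-[(dimethylamino)methyl]-5-methyl-3-(1-oxopropan-2-ylidene)-7-(triethylsilyloxy)cycloheptyl]propan-2-yl acetate (C4 epimers; alkene isomers) | CC[Si](CC)(CC)O[C@@H]1C[C@H](C)C(CN(C)C)C(=C(C)C=O)[C@H](O[Si](C)(C)C(C)(C)C)[C@@H]1C(C)(C)OC(C)=O | intermediate
29 | trimethylammonium iodide of 28 (formed in the flask) | CC[Si](CC)(CC)O[C@@H]1C[C@H](C)C(C[N+](C)(C)C)C(=C(C)C=O)[C@H](O[Si](C)(C)C(C)(C)C)[C@@H]1C(C)(C)OC(C)=O.[I-] | intermediate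
30 | 2-[(1R,2R,3E,5S,7R)-2-(tert-butyldimethylsilyloxy)-5-methyl-4-methylidene-3-(1-oxopropan-2-ylidene)-7-(triethylsilyloxy)cycloheptyl]propan-2-yl acetate (formyl group cis to C1) | CC[Si](CC)(CC)O[C@@H]1C[C@H](C)C(=C)/C(=C(/C)C=O)[C@H](O[Si](C)(C)C(C)(C)C)[C@@H]1C(C)(C)OC(C)=O | intermediate
31 | O-silylated 30, the 1-silyloxypentadienyl cation over C3–C4–C5–C1–C2, as triflate (formed in the flask) | CC[Si](CC)(CC)O[C@@H]1C[C@H](C)C(=C)/C(=C(/C)C=[O+][Si](C)(C)C(C)(C)C)[C@H](O[Si](C)(C)C(C)(C)C)[C@@H]1C(C)(C)OC(C)=O.[O-]S(=O)(=O)C(F)(F)F | intermediate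
32 | ring-closed allyl cation over C4–C5–C1 with sp3 C3 bearing H and OTBS, as triflate (formed in the flask; drawn with the charge on C1) | CC[Si](CC)(CC)O[C@@H]1C[C@H](C)[C+]2CC(O[Si](C)(C)C(C)(C)C)C(C)=C2[C@H](O[Si](C)(C)C(C)(C)C)[C@@H]1C(C)(C)OC(C)=O.[O-]S(=O)(=O)C(F)(F)F | intermediate
33 | 2-[(4R,5R,6R,8S)-2,4-bis(tert-butyldimethylsilyloxy)-3,8-dimethyl-6-(triethylsilyloxy)-1,4,5,6,7,8-hexahydroazulen-5-yl]propan-2-yl acetate | CC[Si](CC)(CC)O[C@@H]1C[C@H](C)C2=C(C(C)=C(O[Si](C)(C)C(C)(C)C)C2)[C@H](O[Si](C)(C)C(C)(C)C)[C@@H]1C(C)(C)OC(C)=O | intermediate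
34 | C1–C5 epoxide of 33 on the face opposite the C10 methyl (formed in the flask) | CC[Si](CC)(CC)O[C@@H]1C[C@H](C)[C@]23O[C@@]3(C(C)=C(O[Si](C)(C)C(C)(C)C)C2)[C@H](O[Si](C)(C)C(C)(C)C)[C@@H]1C(C)(C)OC(C)=O | intermediate
35 | 2-[(4R,5R,6R,8S,8aR)-4-(tert-butyldimethylsilyloxy)-8a-hydroxy-3,8-dimethyl-2-oxo-6-(triethylsilyloxy)-1,2,4,5,6,7,8,8a-octahydroazulen-5-yl]propan-2-yl acetate | CC[Si](CC)(CC)O[C@@H]1C[C@H](C)[C@]2(O)CC(=O)C(C)=C2[C@H](O[Si](C)(C)C(C)(C)C)[C@@H]1C(C)(C)OC(C)=O | intermediate
36 | 2-[(4R,5R,6R,8S,8aR)-4-(tert-butyldimethylsilyloxy)-6,8a-dihydroxy-3,8-dimethyl-2-oxo-1,2,4,5,6,7,8,8a-octahydroazulen-5-yl]propan-2-yl acetate | O[C@@H]1C[C@H](C)[C@]2(O)CC(=O)C(C)=C2[C@H](O[Si](C)(C)C(C)(C)C)[C@@H]1C(C)(C)OC(C)=O | intermediate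
37 | (2Z)-2-methylbut-2-enoic acid (angelic acid) | C/C=C(/C)C(=O)O | starting material
38 | (2Z)-2-methylbut-2-enoic 2,4,6-trichlorobenzoic anhydride (formed in the flask) | C/C=C(/C)C(=O)OC(=O)c1c(Cl)cc(Cl)cc1Cl | intermediate
39 | (4R,5R,6R,8S,8aR)-5-(2-acetoxypropan-2-yl)-4-(tert-butyldimethylsilyloxy)-8a-hydroxy-3,8-dimethyl-2-oxo-1,2,4,5,6,7,8,8a-octahydroazulen-6-yl (2Z)-2-methylbut-2-enoate | C/C=C(/C)C(=O)O[C@@H]1C[C@H](C)[C@]2(O)CC(=O)C(C)=C2[C@H](O[Si](C)(C)C(C)(C)C)[C@@H]1C(C)(C)OC(C)=O | intermediate
40 | (4R,5S,6R,8S,8aR)-5-(2-acetoxypropan-2-yl)-4,8a-dihydroxy-3,8-dimethyl-2-oxo-1,2,4,5,6,7,8,8a-octahydroazulen-6-yl (2Z)-2-methylbut-2-enoate | C/C=C(/C)C(=O)O[C@@H]1C[C@H](C)[C@]2(O)CC(=O)C(C)=C2[C@H](O)[C@@H]1C(C)(C)OC(C)=O | target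

## Step count and least certain steps

Total step count: 23. Longest linear sequence: 23 steps (1 → 40); the route is fully linear, with 3, 7, 10, 20 and 37 brought in as commercial reagents.

**Step 19 (key step).** The most likely failure is plain enol silylation without ring closure: loss of the C6 proton from cation 31 may outrun the 4π closure, because the oxygen-stabilised open cation is lower in energy than the ring-closed allyl cation. Incomplete interconversion of the alkene isomers of 30 or proton shifts in the cyclopentadiene product may also lower the outcome. Fallback, from ketone 24 back to 33 (bypassing 25–30): kinetic enolate formation at C1 (lithium diisopropylamide, THF, −78 °C) and alkylation with 1-bromobut-2-yne should give the 4-(but-2-yn-1-yl) ketone F1. Gold-catalysed hydration (Ph3PAuNTf2, wet dioxane), directed to the alkyne carbon nearer the ring by participation of the ring carbonyl, should give the 1,4-diketone F2. Intramolecular aldol condensation (KOtBu, tBuOH/THF) closes the cyclopentenone to the 1-deoxy enone F3, and γ-deprotonative silylation (TBSOTf, Et3N, CH2Cl2) at C1 gives 33.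

**Step 17.** Enolisation may occur toward C6 instead of C1, or the iminium ion may attack the α-carbon; either would divert the one-carbon unit or scramble C6, and the s-cis dienal formed in step 18 may dimerise. Fallback, from ketone 24 back to 30 (bypassing 25–28), fixing the regiochemistry at the ketone enolate stage: kinetic enolate formation and reaction with gaseous formaldehyde should give the 4-(hydroxymethyl) ketone F4. Acylation (pivaloyl chloride, pyridine) gives the pivalate F5, addition of 3 (LaCl3·2LiCl, THF, −78 °C) gives the tertiary allylic alcohol F6, and oxidative transposition with pyridinium chlorochromate gives the enal pivalate F7. DBU then eliminates pivalate from C2 by the vinylogous E1cB path to give 30.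

**Step 20.** The dioxirane may attack the enol ether double bond (hydroxylation at C4), approach with poor facial selectivity, or the silyl group may migrate to the new C1 oxygen instead of being hydrolysed. Fallback, from 33 back to 35: sensitised photo-oxygenation (O2, tetraphenylporphyrin, visible light, CH2Cl2, −78 °C) adds singlet oxygen across C3 and C1 of the cyclopentadiene from the open face to give the endoperoxide F8. Reduction of the O–O bond with thiourea in methanol leaves a silyl hemiketal at C3 that collapses to the ketone, giving 35.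

**Step 15.** The alkenyl Grignard reagent may attack the tertiary acetate, or the acetyl group may migrate to the new tertiary alkoxide, because the ketone is hindered on both sides. Fallback, from ketone 24 back to 26, without a strong nucleophile: kinetic enol triflate formation toward C1 (KHMDS, N-phenyltriflimide, THF, −78 °C) should give the enol triflate F9. Suzuki coupling with isopropenylboronic acid pinacol ester (Pd(PPh3)4, K3PO4) gives the diene F10, and hydroboration of the terminal alkene (9-BBN; then NaBO3) gives the primary alcohol F11. Dess–Martin oxidation gives the β,γ-unsaturated aldehyde F12, and DBU moves the double bond into conjugation to give 26.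

**Step 14.** Facial selectivity may be poor, because the cycloheptenone is conformationally mobile and the shielding substituents are one and two atoms away from C10. Fallback, from enone 23 back to 24, replacing substrate control by reagent control: copper hydride conjugate reduction with a chiral bisphosphine (Cu(OAc)2, the DTBM-SEGPHOS enantiomer matched to the substrate, polymethylhydrosiloxane, tert-butanol, toluene) delivers hydride to C10 and gives 24 directly; no new compound is formed (F0).

## Further compounds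

F1 | step 19 | 2-[(1R,2R,5S,7R)-4-(but-2-yn-1-yl)-2-(tert-butyldimethylsilyloxy)-5-methyl-3-oxo-7-(triethylsilyloxy)cycloheptyl]propan-2-yl acetate (C4 epimers) | CC[Si](CC)(CC)O[C@@H]1C[C@H](C)C(CC#CC)C(=O)[C@H](O[Si](C)(C)C(C)(C)C)[C@@H]1C(C)(C)OC(C)=O
F2 | step 19 | 2-[(1R,2R,5S,7R)-2-(tert-butyldimethylsilyloxy)-5-methyl-3-oxo-4-(2-oxobutyl)-7-(triethylsilyloxy)cycloheptyl]propan-2-yl acetate (C4 epimers) | CC[Si](CC)(CC)O[C@@H]1C[C@H](C)C(CC(=O)CC)C(=O)[C@H](O[Si](C)(C)C(C)(C)C)[C@@H]1C(C)(C)OC(C)=O
F3 | step 19 | 2-[(4R,5R,6R,8S)-4-(tert-butyldimethylsilyloxy)-3,8-dimethyl-2-oxo-6-(triethylsilyloxy)-1,2,4,5,6,7,8,8a-octahydroazulen-5-yl]propan-2-yl acetate (C8a epimers) | CC[Si](CC)(CC)O[C@@H]1C[C@H](C)C2CC(=O)C(C)=C2[C@H](O[Si](C)(C)C(C)(C)C)[C@@H]1C(C)(C)OC(C)=O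
F4 | step 17 | 2-[(1R,2R,5S,7R)-2-(tert-butyldimethylsilyloxy)-4-(hydroxymethyl)-5-methyl-3-oxo-7-(triethylsilyloxy)cycloheptyl]propan-2-yl acetate (C4 epimers) | CC[Si](CC)(CC)O[C@@H]1C[C@H](C)C(CO)C(=O)[C@H](O[Si](C)(C)C(C)(C)C)[C@@H]1C(C)(C)OC(C)=O
F5 | step 17 | 2-[(1R,2R,5S,7R)-2-(tert-butyldimethylsilyloxy)-5-methyl-3-oxo-4-[(pivaloyloxy)methyl]-7-(triethylsilyloxy)cycloheptyl]propan-2-yl acetate (C4 epimers) | CC[Si](CC)(CC)O[C@@H]1C[C@H](C)C(COC(=O)C(C)(C)C)C(=O)[C@H](O[Si](C)(C)C(C)(C)C)[C@@H]1C(C)(C)OC(C)=O
F6 | step 17 | 2-[(1R,2R,5S,7R)-2-(tert-butyldimethylsilyloxy)-3-hydroxy-5-methyl-4-[(pivaloyloxy)methyl]-3-(prop-1-en-2-yl)-7-(triethylsilyloxy)cycloheptyl]propan-2-yl acetate (C3 and C4 epimers) | CC[Si](CC)(CC)O[C@@H]1C[C@H](C)C(COC(=O)C(C)(C)C)C(O)(C(C)=C)[C@H](O[Si](C)(C)C(C)(C)C)[C@@H]1C(C)(C)OC(C)=O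
F7 | step 17 | 2-[(1R,2R,5S,7R)-2-(tert-butyldimethylsilyloxy)-5-methyl-3-(1-oxopropan-2-ylidene)-4-[(pivaloyloxy)methyl]-7-(triethylsilyloxy)cycloheptyl]propan-2-yl acetate (C4 epimers; alkene isomers) | CC[Si](CC)(CC)O[C@@H]1C[C@H](C)C(COC(=O)C(C)(C)C)C(=C(C)C=O)[C@H](O[Si](C)(C)C(C)(C)C)[C@@H]1C(C)(C)OC(C)=O
F8 | step 20 | 2-[(4R,5R,6R,8S)-2,4-bis(tert-butyldimethylsilyloxy)-2,8a-epidioxy-3,8-dimethyl-6-(triethylsilyloxy)-1,2,4,5,6,7,8,8a-octahydroazulen-5-yl]propan-2-yl acetate (peroxide bridge on the face opposite the C8 methyl) | CC[Si](CC)(CC)O[C@@H]1C[C@H](C)[C@@]23CC(O[Si](C)(C)C(C)(C)C)(OO2)C(C)=C3[C@H](O[Si](C)(C)C(C)(C)C)[C@@H]1C(C)(C)OC(C)=O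
F9 | step 15 | 2-[(1R,2R,5S,7R)-2-(tert-butyldimethylsilyloxy)-5-methyl-7-(triethylsilyloxy)-3-(trifluoromethanesulfonyloxy)cyclohept-3-en-1-yl]propan-2-yl acetate | CC[Si](CC)(CC)O[C@@H]1C[C@H](C)C=C(OS(=O)(=O)C(F)(F)F)[C@H](O[Si](C)(C)C(C)(C)C)[C@@H]1C(C)(C)OC(C)=O
F10 | step 15 | 2-[(1R,2R,5S,7R)-2-(tert-butyldimethylsilyloxy)-5-methyl-3-(prop-1-en-2-yl)-7-(triethylsilyloxy)cyclohept-3-en-1-yl]propan-2-yl acetate | CC[Si](CC)(CC)O[C@@H]1C[C@H](C)C=C(C(C)=C)[C@H](O[Si](C)(C)C(C)(C)C)[C@@H]1C(C)(C)OC(C)=O
F11 | step 15 | 2-[(1R,2R,5S,7R)-2-(tert-butyldimethylsilyloxy)-3-(1-hydroxypropan-2-yl)-5-methyl-7-(triethylsilyloxy)cyclohept-3-en-1-yl]propan-2-yl acetate (side-chain epimers) | CC[Si](CC)(CC)O[C@@H]1C[C@H](C)C=C(C(C)CO)[C@H](O[Si](C)(C)C(C)(C)C)[C@@H]1C(C)(C)OC(C)=O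
F12 | step 15 | 2-[(1R,2R,5S,7R)-2-(tert-butyldimethylsilyloxy)-5-methyl-3-(1-oxopropan-2-yl)-7-(triethylsilyloxy)cyclohept-3-en-1-yl]propan-2-yl acetate (side-chain epimers) | CC[Si](CC)(CC)O[C@@H]1C[C@H](C)C=C(C(C)C=O)[C@H](O[Si](C)(C)C(C)(C)C)[C@@H]1C(C)(C)OC(C)=O
F0 | step 14 | none | none
A1 | alternative 1 | methyl (8S)-6-(tert-butyldimethylsilyloxy)-3,8-dimethyl-2-(triisopropylsilyloxy)-1,4,7,8-tetrahydroazulene-5-carboxylate | CC(C)(C)[Si](C)(C)OC1=C(C(=O)OC)CC2=C(CC(O[Si](C(C)C)(C(C)C)C(C)C)=C2C)[C@@H](C)C1
A2 | alternative 2 | 2-[(4R,5R,6R,8S)-4-(tert-butyldimethylsilyloxy)-8-formyl-2,3-dimethyl-6-(triethylsilyloxy)-5,6,7,8-tetrahydro-4H-cyclohepta[b]furan-5-yl]propan-2-yl acetate | CC[Si](CC)(CC)O[C@@H]1C[C@H](C=O)c2oc(C)c(C)c2[C@H](O[Si](C)(C)C(C)(C)C)[C@@H]1C(C)(C)OC(C)=O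
A3 | alternative 3 | 2-[(4R,5R,6R)-4-(tert-butyldimethylsilyloxy)-3,8-dimethyl-2-oxo-6-(triethylsilyloxy)-1,2,4,5,6,7-hexahydroazulen-5-yl]propan-2-yl acetate | CC[Si](CC)(CC)O[C@@H]1CC(C)=C2CC(=O)C(C)=C2[C@H](O[Si](C)(C)C(C)(C)C)[C@@H]1C(C)(C)OC(C)=O
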